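(The numbers in the tables are simulated for an exercise; scatter was added.)

Amounts first: I follow the left-handed and right-handed product, and their excess e, which is their difference over their sum.

| flask | left-handed substrate | right-handed substrate | coupling partner | temperature | remark | time |
|---|---|---|---|---|---|---|
| amber | 0.10 M | 0.10 M | 4.2 equiv | 2 °C | run made earlier |  |
| green | 0.10 M | 0.10 M | 6.6 equiv | 30 °C | run made earlier |  |
| grey | 0.050 M | 0.050 M | 3 equiv | 2 °C | run made earlier |  |
| east | 0.10 M | 0.10 M | 3.00 equiv | 40 °C |  | 25 h |
| north-west | 0.10 M | 0.10 M | 3.00 equiv | 15 °C |  | 25 h |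
| north | 0.10 M | 0.10 M | 3.00 equiv |  | at −10 °C until 20 h, from then on at 40 °C | 25 h |
| south | 0.10 M | 0.10 M | 3.00 equiv | −10 °C |  | 25 h |

| run | time / h | left-handed product / % | right-handed product / % |
|---|---|---|---|
| amber | 12.0 | 1.3 | 0 |
| amber | 25.0 | 0.4 | 0 |
| amber | 48.0 | 2.2 | 1.6 |
| amber | 72.0 | 2.8 | 1.9 |
| amber | 144 | 6.9 | 1.8 |
| green | 3.00 | 5.2 | 1.8 |
| green | 6.00 | 8.6 | 2.7 |
| green | 12.0 | 12.7 | 5.5 |
| green | 20.0 | 15.4 | 6.9 |
| green | 40.0 | 15.0 | 11.0 |
| grey | 12.0 | 1.0 | 0.1 |
| grey | 40.0 | 0.5 | 1.9 |
| grey | 72.0 | 0.4 | 0 |
| grey | 120 | 1.7 | 0 |
| grey | 144 | 0.4 | 1.3 |

(each reading ± 1 percentage point)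

* which flask leads in excess of left-handed product over right-handed product ("all alike" within 1.5 percentage points) (east / north-west / north / south / all alike)
* excess of left-handed product over right-handed product at the end, east
* excess of left-handed product over right-handed product at the end, north-west
* excess of left-handed product over right-handed product at the end, north
* excess of left-handed product over right-handed product at the end, south

- coupling partner is single-handed; left-handed substrate and right-handed substrate are mirror images of each other, charged as a racemate, each of them at the stated concentration
- steps thought possible: left-handed product <-> right-handed product; coupling partner + left-handed substrate -> left-handed product; coupling partner <-> dormant form; coupling partner -> decomposed reagent; coupling partner + right-handed substrate -> right-handed product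
- an excess is the difference of the two amounts in percent of their sum
- an excess is below zero if the other one leads
- the handed part of coupling partner does not stay in what it makes, so the products of the two hands are mirror images too

The products are mirror images, so the step between them (racemisation) takes e towards zero. I therefore reckon with the fraction of e left, not the amount made: f = exp(−λτ), with τ the age of the product. In the green run e falls from 38.1% at 20.0 h to 15.4% at 40.0 h. So I read λ = 0.0454 h⁻¹, the rate at which excess is lost to racemisation.

One objection: the green total still rises from 22.3% to 26.0%, and fresh product slows the fall, so this λ reads low. I keep it as a reading.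

A second objection: λ belongs to 30 °C. I assume a factor 3 for the span from 30 °C to 40 °C, and the same factor per equal span elsewhere. That gives 0.136 h⁻¹ at 40 °C and 0.00873 h⁻¹ at 15 °C.

Age needs care too. In north-west and south I take τ at the middle of the run, which gives f = 0.897 and 0.993. The amber run, at 2 °C, shows 1.3% after 12.0 h, and north's first stretch at −10 °C is colder, so I date north's product from the change at 20 h, and the middle of its hot stretch gives f = 0.712. I expect east to make its product early, so I date it from the time of green's second reading, which takes τ as 19.0 h, and f = 0.0753.

For the start excess I average green's first reading and amber's last, e₀ = 53.6%. The doubt stays here: amber's e scatters by about 18.8%, and I hold e₀ the same at each temperature by assumption.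

My reckoning gives east 4.04%, north-west 48.1%, north 38.1% and south 53.2%, so south leads north-west, by less than that scatter.

The forecast also names south, with east 5%, north-west 51%, north 36% and south 57%. For south it says “no racemisation, so the intrinsic value”. Its south stands higher than my e₀.

The flasks give north-west in the lead: east 2.25%, north-west 59.7%, north 44.3%, south 46.9%.

    left-handed product ⇌ right-handed product (k = 0.00148 min⁻¹, Ea = 100 kJ mol⁻¹)
    coupling partner + left-handed substrate → left-handed product (k = 0.00318 M⁻¹ min⁻¹, Ea = 85.0 kJ mol⁻¹)
    coupling partner ⇌ dormant form (K = 0.600, k = 1.12 × 10⁻⁴ min⁻¹, Ea = 121 kJ mol⁻¹, ΔH = −32.0 kJ mol⁻¹)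
    coupling partner → decomposed reagent (k = 0.00416 min⁻¹, Ea = 108 kJ mol⁻¹)
    coupling partner + right-handed substrate → right-handed product (k = 4.13 × 10⁻⁴ M⁻¹ min⁻¹, Ea = 71.0 kJ mol⁻¹)
    (constants at 40 °C)

The activation energy of the step to right-handed product minus that of the step to left-handed product is −14.0 kJ mol⁻¹. Dividing by my fraction left puts the start excess of north-west near 66.6% and of south near 47.2%. The repeat of east at 25 °C, with my λ = 0.0262 h⁻¹ and f = 0.721, ended at 48.0%, which puts its start excess near 66.6%.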